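**Strategy.** The γ-lactone is cis-fused to the ten-membered ring at C6–C7, and O6 and O8 are 1,3-syn on a chain whose C7 branch is anti to both. This triad is read as a pentofuranose: C5–C9 are carried as a methyl α-D-arabinofuranoside whose ring oxygen is the later C8–O. The precursor of the key step is this furanoside with a mesylate on C6 and a 1-borylvinyl arm on C7. In one operation the boronate takes up CO2 (C11–C12 bond) and the carboxylate displaces the mesylate with inversion (O–C6 bond), giving the cis-lactone. The temporary C5–O8 acetal is then opened by Z-iodo-olefination, the ring closed at C3–C4 by Nozaki–Hiyama–Kishi coupling, and the epoxide added last.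

Key step: step 10

Remark: atom labels follow germacranolide numbering (ring C1–C10: C1/C10 epoxide carbons, C3 acetoxy carbon, C4=C5 olefin, C6 lactone-oxygen carbon, C7 ring-fusion carbon, C8 methacryloyloxy carbon; C11 lactone α-carbon, C12 lactone carbonyl, C13 exocyclic methylene, C14/C15 methyls on C10/C4). Sugar positions C1–C5 of the furanoside correspond to C5–C9. NAP = 2-naphthylmethyl.

Step 1
Reactants: 1 pent-3-yn-1-ol
Product: 2 2-[(pent-3-yn-1-yloxy)methyl]naphthalene
Conditions: NaH, 2-(bromomethyl)naphthalene, Bu4NI (cat.), THF, 0 °C to rt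
Reagents that add atoms: 2-(bromomethyl)naphthalene, BrCc1ccc2ccccc2c1
Why: Williamson ether synthesis, in which the primary alkoxide displaces the benzylic bromide and installs a NAP ether that tolerates organometallics, fluoride and aqueous acid and is cleaved oxidatively in step 14.

Step 2
Reactants: 2 2-[(pent-3-yn-1-yloxy)methyl]naphthalene
Product: 4 2-({[(3E)-4-iodopent-3-en-1-yl]oxy}methyl)naphthalene, via alkenylzirconocene 3 (not isolated)
Conditions: Cp2Zr(H)Cl (2 equiv), THF, 50 °C; then I2, 0 °C
Reagents that add atoms: iodine, II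
Why: Hydrozirconation–iodination (Schwartz reagent), in which syn H–Zr addition with equilibration under excess reagent places zirconium on the methyl-bearing alkyne carbon and iodinolysis with retention gives the E-iodoalkene that later becomes the E-C1=C10 olefin.

Step 3
Reactants: 5 methyl α-D-arabinofuranoside
Product: 6 methyl 5-O-(tert-butyldiphenylsilyl)-α-D-arabinofuranoside
Conditions: TBDPSCl, imidazole, DMF, 0 °C
Reagents that add atoms: tert-butyl(chloro)diphenylsilane, CC(C)(C)[Si](Cl)(c1ccccc1)c1ccccc1
Why: Selective silylation of the only primary hydroxyl by a bulky silyl chloride leaves the trans-2,3-diol (the C6 and C7 oxygens) free for the next step.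

Step 4
Reactants: 6 methyl 5-O-(tert-butyldiphenylsilyl)-α-D-arabinofuranoside
Product: 7 methyl 2,3-anhydro-5-O-(tert-butyldiphenylsilyl)-α-D-lyxofuranoside
Conditions: PPh3, DIAD, THF, 0 to 60 °C
Reagents that add atoms: none
Why: Mitsunobu cyclodehydration of a trans-vicinal diol, in which the C7 hydroxyl is activated as the oxyphosphonium ion and the more acidic C6 hydroxyl next to the acetal closes onto C7 with inversion, so that the epoxide lies on the face of the C8 side chain (lyxo) and C6 keeps its arabinose configuration.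

Step 5
Reactants: 7 methyl 2,3-anhydro-5-O-(tert-butyldiphenylsilyl)-α-D-lyxofuranoside
Product: 8 methyl 2,3-anhydro-α-D-lyxofuranoside
Conditions: TBAF, THF, 0 °C
Reagents that add atoms: none
Why: Fluoride-induced Si–O cleavage frees the primary C9 hydroxyl, which lies on the same face as the epoxide oxygen and cannot reach the backside of either epoxide carbon.

Step 6
Reactants: 8 methyl 2,3-anhydro-α-D-lyxofuranoside; 4 2-({[(3E)-4-iodopent-3-en-1-yl]oxy}methyl)naphthalene
Product: 12 methyl 2,3-anhydro-5-deoxy-5-C-[(2E)-5-(naphthalen-2-ylmethoxy)pent-2-en-2-yl]-α-D-lyxofuranoside, via triflate 9 (not isolated), via alkenyllithium 10 (not isolated), via alkenylmagnesium bromide 11 (not isolated)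
Conditions: 8: Tf2O, 2,6-lutidine, CH2Cl2, −78 °C; 4: t-BuLi (2 equiv), Et2O, −78 °C, then MgBr2·OEt2; combined with CuBr·SMe2 (10 mol %), THF, −40 to 0 °C
Reagents that add atoms: none
Why: Copper-catalysed cross-coupling of a primary alkyl triflate with an alkenyl Grignard reagent (Kochi/Kotsuki-type sp3–sp2 coupling) forms C9–C10, with iodine–lithium exchange, transmetalation and coupling all retaining the E-geometry and the triflate reacting much faster than the ring-fused epoxide at low temperature.

Step 7
Reactants: 12 methyl 2,3-anhydro-5-deoxy-5-C-[(2E)-5-(naphthalen-2-ylmethoxy)pent-2-en-2-yl]-α-D-lyxofuranoside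
Product: 13 methyl 3,5-dideoxy-3-C-ethynyl-5-C-[(2E)-5-(naphthalen-2-ylmethoxy)pent-2-en-2-yl]-α-D-arabinofuranoside
Conditions: LiC≡CH·H2NCH2CH2NH2, DMSO, rt to 45 °C
Reagents that add atoms: lithium acetylide (ethylenediamine complex), [Li+].[C-]#C.NCCN
Why: SN2 epoxide opening by acetylide, which occurs at C7 (remote from the deactivating acetal carbon) anti to the epoxide oxygen and to the C8 side chain, sets C7 and leaves the C6 hydroxyl trans to the ethynyl group (arabino configuration).

Step 8
Reactants: 13 methyl 3,5-dideoxy-3-C-ethynyl-5-C-[(2E)-5-(naphthalen-2-ylmethoxy)pent-2-en-2-yl]-α-D-arabinofuranoside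
Product: 15 methyl 3,5-dideoxy-5-C-[(2E)-5-(naphthalen-2-ylmethoxy)pent-2-en-2-yl]-3-C-[1-(4,4,5,5-tetramethyl-1,3,2-dioxaborolan-2-yl)ethenyl]-α-D-arabinofuranoside, via alkenylalane 14 (not isolated)
Conditions: NiCl2(dppp) (3 mol %), i-Bu2AlH (2.3 equiv), THF, 0 to 22 °C; then MeOBpin, 0 to 22 °C; aq. Rochelle salt
Reagents that add atoms: 2-methoxy-4,4,5,5-tetramethyl-1,3,2-dioxaborolane, COB1OC(C)(C)C(C)(C)O1
Why: Nickel-catalysed α-selective (Markovnikov) hydroalumination of the terminal alkyne followed by aluminium-to-boron exchange places boron on C11 of a 1,1-disubstituted alkene, the first equivalent of hydride only deprotonating the C6 hydroxyl.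

Step 9
Reactants: 15 α-alkenylboronate alcohol
Product: 16 methyl 3,5-dideoxy-2-O-methanesulfonyl-5-C-[(2E)-5-(naphthalen-2-ylmethoxy)pent-2-en-2-yl]-3-C-[1-(4,4,5,5-tetramethyl-1,3,2-dioxaborolan-2-yl)ethenyl]-α-D-arabinofuranoside
Conditions: MsCl, Et3N, CH2Cl2, 0 °C
Reagents that add atoms: methanesulfonyl chloride, CS(=O)(=O)Cl
Why: Sulfonylation of the only free hydroxyl proceeds with retention at C6 and turns O6 into a leaving group on the face opposite to the C7 alkenyl arm.

Step 10
Reactants: 16 mesylate boronate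
Product: 18 methyl 3-C-(1-carboxyethenyl)-3,5-dideoxy-5-C-[(2E)-5-(naphthalen-2-ylmethoxy)pent-2-en-2-yl]-α-D-ribofuranoside 2-O-lactone (cis-fused α-methylene-γ-lactone), via cesium carboxylate 17 (not isolated)
Conditions: (IPr)CuCl (chloro[1,3-bis(2,6-diisopropylphenyl)imidazol-2-ylidene]copper, 5 mol %), CsF (3 equiv), CO2 (1 atm), DMF, 90 °C
Reagents that add atoms: carbon dioxide, O=C=O
Why: Fluoride converts the pinacol boronate into a fluoroborate that transmetalates to the carbene–copper centre, the alkenylcopper inserts CO2 at C11 (C11–C12 bond), and the cesium acrylate 17 so released attacks C6 from the face anti to the mesylate (O–C6 bond). The closest known reaction types are the copper-catalysed carboxylation of alkenylboronic esters with CO2 and the SN2 lactonisation of cesium carboxylates onto secondary sulfonates. One ring is closed, the γ-lactone, in a 5-exo-tet mode that gives a cis-fused tetrahydrofuro[3,4-b]furan-2-one. The one new stereocentre, C6, is inverted from the arabino to the ribo configuration; it is controlled by the C6 configuration taken from D-arabinose and by the C7 configuration set in step 7, which holds the carboxylate on the face opposite to the leaving group. The step needs substitution at C6 to win over elimination and over direct reaction of the alkenylcopper with the mesylate: H5 and H7 are both cis to the mesylate on the furanose, so no anti-periplanar elimination is open, CO2 insertion into the alkenylcopper should be fast at one atmosphere, and the rigid template holds the carboxylate oxygen behind C6. The site of carboxylation is fixed by the position of boron, so no regiochemical choice arises at C11.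

Step 11
Reactants: 18 bicyclic lactone methyl furanoside
Product: 19 lactol (anomeric mixture) of 18, hydroxyl in place of the anomeric methoxy group
Conditions: 2 M HCl, THF, 45 °C
Reagents that add atoms: water, O
Why: Acid-catalysed hydrolysis of the methyl furanoside through the ring oxocarbenium ion should give the lactol without touching the lactone, the NAP ether or the stereocentres C6–C8.

Step 12
Reactants: 19 lactol
Product: 20 seco alcohol: cis-fused α-methylene-γ-lactone carrying the (Z)-2-iodoprop-1-enyl group on C6 and, on C7, the chain C8H(OH)–C9H2–C10(CH3)=C1H–C2H2–C3H2–ONAP (E); C6, C7, C8 as in the target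
Conditions: EtPPh3I, n-BuLi, THF, rt; I2, −78 °C; NaN(SiMe3)2, −20 °C; then 19, −78 to −30 °C; AcOH at −78 °C
Reagents that add atoms: ethyltriphenylphosphonium iodide, CC[P+](c1ccccc1)(c1ccccc1)c1ccccc1.[I-]; iodine, II
Why: Stork–Zhao olefination (Wittig reaction of the α-iodo ylide Ph3P=C(I)CH3), in which the ylide reacts with the hydroxy-aldehyde form of the lactol through the kinetically favoured cis-oxaphosphetane to give the Z-2-iodoalkene (iodine cis to C6), opens the temporary furanose ring and frees the C8 hydroxyl.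

Step 13
Reactants: 20 seco alcohol
Product: 21 C8 methacrylate of 20
Conditions: methacrylic anhydride, Et3N, DMAP (cat.), CH2Cl2, 0 °C
Reagents that add atoms: methacrylic anhydride, C=C(C)C(=O)OC(=O)C(C)=C
Why: DMAP-catalysed acylation of the single free secondary hydroxyl installs the C8 methacrylate under mild base with retention at C8.

Step 14
Reactants: 21 methacrylate NAP ether
Product: 22 primary C3 alcohol (NAP removed)
Conditions: DDQ, CH2Cl2/pH 7 buffer, 0 °C to rt
Reagents that add atoms: none
Why: Oxidative cleavage of the NAP ether by DDQ (hydride abstraction at the naphthylmethyl position, then hydrolysis) should free the C3 alcohol while the esters, the lactone, the iodoalkene and the isolated olefin stay untouched.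

Step 15
Reactants: 22 primary alcohol
Product: 23 C3 aldehyde
Conditions: Dess–Martin periodinane, NaHCO3, CH2Cl2, 0 °C
Reagents that add atoms: none
Why: Dess–Martin oxidation under bicarbonate buffer gives the β,γ-unsaturated aldehyde without acid or base strong enough to move the C1=C10 double bond into conjugation, and the aldehyde is used crude.

Step 16
Reactants: 23 iodoalkene aldehyde
Product: 24 (3S,6S,7R,8R)-3-hydroxy-8-(methacryloyloxy)germacra-1(10)E,4Z,11(13)-trien-12,6-olide
Conditions: CrCl2 (10 equiv), NiCl2 (2 mol %), DMSO/THF 3:1, rt, 2 mM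
Reagents that add atoms: none
Why: Intramolecular Nozaki–Hiyama–Kishi reaction, in which nickel-catalysed activation of the Z-iodoalkene and transfer to chromium give an alkenylchromium that adds only to the aldehyde and closes the ten-membered ring at C3–C4 with retention of the Z-olefin, the C3 carbinol being set in the ring-closing transition state where addition to the aldehyde face turned away from the cis-lactone is expected to give 3S.

Step 17
Reactants: 24 macrocyclic allylic alcohol
Product: 25 C3 acetate of 24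
Conditions: Ac2O, pyridine, DMAP (cat.), CH2Cl2, 0 °C
Reagents that add atoms: acetic anhydride, CC(=O)OC(C)=O
Why: Acyl transfer to the allylic C3 hydroxyl gives the acetate with retention at C3.

Step 18
Reactants: 25 macrocyclic triene
Product: 26 target, (1R,3S,6S,7R,8R,10R)-3-acetoxy-1,10-epoxy-8-(methacryloyloxy)germacra-4Z,11(13)-dien-12,6-olide
Conditions: D-fructose-derived Shi ketone (30 mol %), Oxone (2KHSO5·KHSO4·K2SO4), K2CO3, Bu4NHSO4, MeCN/dimethoxymethane/aq. Na2B4O7–EDTA buffer, 0 °C
Reagents that add atoms: potassium peroxymonosulfate (from Oxone), [K+].[O-]S(=O)(=O)OO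
Why: Shi asymmetric epoxidation, in which the dioxirane of the chiral ketone attacks the only electron-rich olefin, the E-trisubstituted C1=C10 bond (C4=C5 is deactivated by two allylic acyloxy groups and the two acrylate olefins are electron-poor), through the spiro transition state that should deliver the (1R,10R)-epoxide on the outer face of the ring.

**Compound list**

1 | pent-3-yn-1-ol | CC#CCCO | starting material
2 | 2-[(pent-3-yn-1-yloxy)methyl]naphthalene | CC#CCCOCc1ccc2ccccc2c1 | intermediate
3 | chlorobis(cyclopentadienyl)[(2E)-5-(naphthalen-2-ylmethoxy)pent-2-en-2-yl]zirconium (not isolated) | C/C(=C\CCOCc1ccc2ccccc2c1)[Zr](Cl)(C1C=CC=C1)C1C=CC=C1 | intermediate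
4 | 2-({[(3E)-4-iodopent-3-en-1-yl]oxy}methyl)naphthalene | C/C(I)=C\CCOCc1ccc2ccccc2c1 | intermediate
5 | methyl α-D-arabinofuranoside | CO[C@@H]1[C@@H](O)[C@H](O)[C@@H](CO)O1 | starting material
6 | methyl 5-O-(tert-butyldiphenylsilyl)-α-D-arabinofuranoside | CO[C@@H]1[C@@H](O)[C@H](O)[C@@H](CO[Si](c2ccccc2)(c2ccccc2)C(C)(C)C)O1 | intermediate
7 | methyl 2,3-anhydro-5-O-(tert-butyldiphenylsilyl)-α-D-lyxofuranoside | CO[C@@H]1[C@H]2O[C@H]2[C@@H](CO[Si](c3ccccc3)(c3ccccc3)C(C)(C)C)O1 | intermediate
8 | methyl 2,3-anhydro-α-D-lyxofuranoside | CO[C@@H]1[C@H]2O[C@H]2[C@@H](CO)O1 | intermediate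
9 | methyl 2,3-anhydro-5-O-(trifluoromethanesulfonyl)-α-D-lyxofuranoside (not isolated) | CO[C@@H]1[C@H]2O[C@H]2[C@@H](COS(=O)(=O)C(F)(F)F)O1 | intermediate
10 | alkenyllithium from 4, lithium in place of iodine with retention (not isolated) | C/C([Li])=C\CCOCc1ccc2ccccc2c1 | intermediate
11 | alkenylmagnesium bromide from 10, geometry retained (not isolated) | C/C([Mg]Br)=C\CCOCc1ccc2ccccc2c1 | intermediate
12 | methyl 2,3-anhydro-5-deoxy-5-C-[(2E)-5-(naphthalen-2-ylmethoxy)pent-2-en-2-yl]-α-D-lyxofuranoside | CO[C@@H]1[C@H]2O[C@H]2[C@@H](C/C(C)=C/CCOCc3ccc4ccccc4c3)O1 | intermediate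
13 | methyl 3,5-dideoxy-3-C-ethynyl-5-C-[(2E)-5-(naphthalen-2-ylmethoxy)pent-2-en-2-yl]-α-D-arabinofuranoside | CO[C@@H]1[C@@H](O)[C@H](C#C)[C@@H](C/C(C)=C/CCOCc2ccc3ccccc3c2)O1 | intermediate
14 | alkenylalane of 13: 1-(diisobutylalumanyl)ethenyl group on C7 and diisobutylaluminium alkoxide on O6 (not isolated) | CO[C@@H]1[C@@H](O[Al](CC(C)C)CC(C)C)[C@H](C(=C)[Al](CC(C)C)CC(C)C)[C@@H](C/C(C)=C/CCOCc2ccc3ccccc3c2)O1 | intermediate
15 | methyl 3,5-dideoxy-5-C-[(2E)-5-(naphthalen-2-ylmethoxy)pent-2-en-2-yl]-3-C-[1-(4,4,5,5-tetramethyl-1,3,2-dioxaborolan-2-yl)ethenyl]-α-D-arabinofuranoside | CO[C@@H]1[C@@H](O)[C@H](C(=C)B2OC(C)(C)C(C)(C)O2)[C@@H](C/C(C)=C/CCOCc3ccc4ccccc4c3)O1 | intermediate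
16 | 2-O-methanesulfonyl derivative of 15 | CO[C@@H]1[C@@H](OS(C)(=O)=O)[C@H](C(=C)B2OC(C)(C)C(C)(C)O2)[C@@H](C/C(C)=C/CCOCc3ccc4ccccc4c3)O1 | intermediate
17 | cesium 2-substituted acrylate of the 2-O-mesyl arabinofuranoside, carboxylate in place of boron (not isolated) | CO[C@@H]1[C@@H](OS(C)(=O)=O)[C@H](C(=C)C(=O)[O-])[C@@H](C/C(C)=C/CCOCc2ccc3ccccc3c2)O1.[Cs+] | intermediate
18 | methyl 3-C-(1-carboxyethenyl)-3,5-dideoxy-5-C-[(2E)-5-(naphthalen-2-ylmethoxy)pent-2-en-2-yl]-α-D-ribofuranoside 2-O-lactone (cis-fused α-methylene-γ-lactone) | CO[C@@H]1[C@@H]2OC(=O)C(=C)[C@@H]2[C@@H](C/C(C)=C/CCOCc3ccc4ccccc4c3)O1 | intermediate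
19 | lactol of 18 (anomeric mixture, C5 hemiacetal) | OC1[C@@H]2OC(=O)C(=C)[C@@H]2[C@@H](C/C(C)=C/CCOCc3ccc4ccccc4c3)O1 | intermediate
20 | seco alcohol: α-methylene-γ-lactone with (Z)-2-iodoprop-1-enyl on C6 and the C8 carbinol chain (E-olefin, NAP ether) on C7; C6, C7, C8 as in the target | C/C(I)=C/[C@@H]1OC(=O)C(=C)[C@@H]1[C@H](O)C/C(C)=C/CCOCc2ccc3ccccc3c2 | intermediate
21 | C8 methacrylate of 20 | C/C(I)=C/[C@@H]1OC(=O)C(=C)[C@@H]1[C@H](OC(=O)C(C)=C)C/C(C)=C/CCOCc2ccc3ccccc3c2 | intermediate
22 | primary C3 alcohol from 21 (NAP removed) | C/C(I)=C/[C@@H]1OC(=O)C(=C)[C@@H]1[C@H](OC(=O)C(C)=C)C/C(C)=C/CCO | intermediate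
23 | C3 aldehyde from 22 | C/C(I)=C/[C@@H]1OC(=O)C(=C)[C@@H]1[C@H](OC(=O)C(C)=C)C/C(C)=C/CC=O | intermediate
24 | (3S,6S,7R,8R)-3-hydroxy-8-(methacryloyloxy)germacra-1(10)E,4Z,11(13)-trien-12,6-olide | C=C(C)C(=O)O[C@@H]1C/C(C)=C/C[C@H](O)/C(C)=C\[C@@H]2OC(=O)C(=C)[C@@H]21 | intermediate
25 | (3S,6S,7R,8R)-3-acetoxy-8-(methacryloyloxy)germacra-1(10)E,4Z,11(13)-trien-12,6-olide | C=C(C)C(=O)O[C@@H]1C/C(C)=C/C[C@H](OC(C)=O)/C(C)=C\[C@@H]2OC(=O)C(=C)[C@@H]21 | intermediate
26 | (1R,3S,6S,7R,8R,10R)-3-acetoxy-1,10-epoxy-8-(methacryloyloxy)germacra-4Z,11(13)-dien-12,6-olide | C=C(C)C(=O)O[C@@H]1C[C@@]2(C)O[C@@H]2C[C@H](OC(C)=O)/C(C)=C\[C@@H]2OC(=O)C(=C)[C@@H]21 | target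

**Total step count:** 18.
**Longest linear sequence:** 16 steps (steps 3–18, from 5 to 26); steps 1–2 make the side fragment 4, which joins in step 6.

**The three steps most likely to fail**

Step 10 (key step). What may go wrong is protodeboronation of the hindered pinacol alkenylboronate, or transmetalation to copper too slow to compete with it, so that no carboxylate reaches C6; displacement next to the acetal carbon may also be slow. The fallback sets out from alkynol 13 and comes back at lactone 18. The alkenylalane 14 of step 8 is quenched with I2 instead of the borate to give the 2-iodoalkene alcohol F1. Palladium-catalysed hydroxycarbonylation (PdCl2(PPh3)2, CO 1 atm, H2O, Et3N, DMF, 60 °C) then forms the C11–C12 bond and gives the hydroxy acrylic acid F2; the trans hydroxyl cannot close a trans-fused lactone, so water takes the acyl group. Mitsunobu lactonisation (PPh3, DIAD, THF, 0 °C) activates O6 and closes the lactone with inversion at C6 to give 18.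

Step 12. What may go wrong is migration of the lactone acyl group to the C8 alkoxide that is set free when the lactolate opens (translactonisation to the isomeric C8 lactone), and conjugate addition of the ylide to the α-methylene lactone, both in competition with olefination. The fallback sets out from lactol 19 and comes back at methacrylate 21, so that the ylide only meets an aldehyde without a free hydroxyl. Reduction (NaBH4, CeCl3·7H2O, MeOH, 0 °C) gives the diol F3. Silylation of the primary hydroxyl (TBSCl, imidazole, CH2Cl2) gives the silyl ether F4. Acylation (methacrylic anhydride, Et3N, DMAP) gives the silyl ether methacrylate F5. Desilylation (HF·pyridine, THF) gives the primary alcohol F6, and Dess–Martin oxidation gives the α-acyloxy aldehyde F7. Stork–Zhao olefination of F7 with Ph3P=C(I)CH3 at −78 °C gives 21.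

Step 16. What may go wrong is poor facial selectivity in the addition of the alkenylchromium to the C3 aldehyde during ring closure. The fallback sets out from aldehyde 23 and comes back at alcohol 24, and sets C3 by reagent control instead. The ring is closed as in step 16 without regard to C3, which gives 24 together with its C3 epimer F8. Dess–Martin oxidation of the mixture gives the macrocyclic enone F9. Corey–Bakshi–Shibata reduction ((R)-2-methyl-CBS-oxazaborolidine, catecholborane, toluene, −78 °C) should then deliver hydride to the enone face that gives the 3S alcohol 24.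

**Further compounds**

F1 | step 10 | methyl 3,5-dideoxy-3-C-(1-iodoethenyl)-5-C-[(2E)-5-(naphthalen-2-ylmethoxy)pent-2-en-2-yl]-α-D-arabinofuranoside | CO[C@@H]1[C@@H](O)[C@H](C(I)=C)[C@@H](C/C(C)=C/CCOCc2ccc3ccccc3c2)O1
F2 | step 10 | methyl 3-C-(1-carboxyethenyl)-3,5-dideoxy-5-C-[(2E)-5-(naphthalen-2-ylmethoxy)pent-2-en-2-yl]-α-D-arabinofuranoside (hydroxy acid) | CO[C@@H]1[C@@H](O)[C@H](C(=C)C(=O)O)[C@@H](C/C(C)=C/CCOCc2ccc3ccccc3c2)O1
F3 | step 12 | diol from reduction of lactol 19 (C5 hydroxymethyl on the lactone, free C8 hydroxyl) | OC[C@@H]1OC(=O)C(=C)[C@@H]1[C@H](O)C/C(C)=C/CCOCc2ccc3ccccc3c2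
F4 | step 12 | C5 tert-butyldimethylsilyl ether of F3 | CC(C)(C)[Si](C)(C)OC[C@@H]1OC(=O)C(=C)[C@@H]1[C@H](O)C/C(C)=C/CCOCc2ccc3ccccc3c2
F5 | step 12 | C8 methacrylate of F4 | CC(C)(C)[Si](C)(C)OC[C@@H]1OC(=O)C(=C)[C@@H]1[C@H](OC(=O)C(C)=C)C/C(C)=C/CCOCc2ccc3ccccc3c2
F6 | step 12 | primary C5 alcohol from F5 | OC[C@@H]1OC(=O)C(=C)[C@@H]1[C@H](OC(=O)C(C)=C)C/C(C)=C/CCOCc2ccc3ccccc3c2
F7 | step 12 | C5 aldehyde from F6 | O=C[C@@H]1OC(=O)C(=C)[C@@H]1[C@H](OC(=O)C(C)=C)C/C(C)=C/CCOCc2ccc3ccccc3c2
F8 | step 16 | C3 epimer of 24, (3R,6S,7R,8R)-3-hydroxy-8-(methacryloyloxy)germacra-1(10)E,4Z,11(13)-trien-12,6-olide | C=C(C)C(=O)O[C@@H]1C/C(C)=C/C[C@@H](O)/C(C)=C\[C@@H]2OC(=O)C(=C)[C@@H]21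
F9 | step 16 | (6S,7R,8R)-8-(methacryloyloxy)-3-oxogermacra-1(10)E,4Z,11(13)-trien-12,6-olide | C=C(C)C(=O)O[C@@H]1C/C(C)=C/CC(=O)/C(C)=C\[C@@H]2OC(=O)C(=C)[C@@H]21
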